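**Retrosynthetic overview**

1. The last bond is the C8–O ester to (2S,3R)-2,3-dimethyloxirane-2-carboxylic acid (from tiglyl alcohol); the C1‑OMe/C9=O pair comes from a C1 ketone/C9 carbinol pair by a C9‑OH‑directed reduction.
2. Key disconnection: the cyclodecene C1–C10 is unveiled from a cis‑fused bicyclo[6.2.0]decane (cyclooctene C1,C4,C5–C10 sharing the C1–C4 bond with cyclobutane C1–C2–C3–C4) by a one‑pot iodolactonisation/Grob fragmentation.
3. Enabling feature: the unit C1(O)–C2–C3–C4(Me)=C5 next to the C6–O/C7 γ‑lactone. The C1–OH donor, the C1–C4 σ‑bond and a C5–I leaving group stand in a 1,3‑relationship, and the iodide is placed by closing the lactone at C6.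
4. The cyclooctene comes from RCM (C6=C7) followed by an Ireland–Claisen shift (C5–O to C7–C11); the arms come from a tethered Reformatsky δ‑lactone (C1–C10 bond) and an alkoxyallylboration (C8–C9 bond).
5. Ring order: cyclopropane (Kulinkovich), cyclobutanone (epoxidation/semipinacol), temporary δ‑lactone, cyclooctene, γ‑lactone, cyclodecene.

Key step: step 13

Remark on the chemistry: germacrane numbering (ring C1–C10, lactone carbons C11–C13) is used for the atoms of all intermediates; the acyl residue is the cis‑dimethyl (tiglic acid‑derived) epoxide, as the target SMILES requires.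

**Route**

Step 1
Reactants: 1 acrolein; 2 ethyl 2-(triphenyl-λ5-phosphanylidene)propanoate
Product: 3 ethyl (2E)-2-methylpenta-2,4-dienoate
Conditions: CH2Cl2, 0 °C → rt
Reagents that add atoms: none
Why: Wittig olefination with a stabilised ylide should give the E dienoate (ester trans to vinyl), the geometry that later fixes the C4/C5 relationship.

Step 2
Reactants: 3 ethyl (2E)-2-methylpenta-2,4-dienoate
Product: 4 1-[(2E)-penta-2,4-dien-2-yl]cyclopropan-1-ol
Conditions: EtMgBr (3 equiv, slow addition), Ti(OiPr)4 (0.3 equiv), THF/Et2O, 0 °C → rt; aq. NH4Cl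
Reagents that add atoms: ethylmagnesium bromide, CC[Mg]Br
Why: Kulinkovich cyclopropanation: the titanacyclopropane from EtMgBr/Ti(OiPr)4 adds twice to the ester carbonyl, so its two CH2 groups become C2 and C3 and the α‑methyl enoate geometry is retained.

Step 3
Reactants: 4 1-[(2E)-penta-2,4-dien-2-yl]cyclopropan-1-ol
Product: 6 (2R)-2-[(1R)-1-hydroxyprop-2-en-1-yl]-2-methylcyclobutan-1-one, via vinyl epoxide 5 (not isolated)
Conditions: Shi ketone (D‑fructose‑derived, 0.3 equiv), Oxone, K2CO3, Bu4NHSO4, MeCN/DMM–aq. buffer (pH 10.5), −10 °C; extraction; BF3·OEt2 (0.1 equiv), CH2Cl2, −78 °C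
Reagents that add atoms: potassium peroxymonosulfate (Oxone), [K+].[O-]S(=O)(=O)OO
Why: Shi asymmetric epoxidation of the more electron‑rich trisubstituted olefin (spiro transition state, facial sense as for trans‑ and trisubstituted olefins) is followed by a semipinacol ring expansion in which a cyclopropane C–C bond migrates to C4 anti to the breaking C4–O bond (inversion at C4, C5–O retained), so the E olefin is translated stereospecifically into the (4R,5R) aldol‑type cyclobutanone.

Step 4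
Reactants: 6 (2R)-2-[(1R)-1-hydroxyprop-2-en-1-yl]-2-methylcyclobutan-1-one; 7 2-bromopropanoyl bromide
Product: 8 (1R)-1-[(1R)-1-methyl-2-oxocyclobutyl]prop-2-en-1-yl (2RS)-2-bromopropanoate
Conditions: pyridine, CH2Cl2, −20 °C
Reagents that add atoms: none
Why: O‑acylation of the hindered allylic alcohol with an acid bromide touches no stereocentre, and the CHBr centre is erased in step 5.

Step 5
Reactants: 8 (1R)-1-[(1R)-1-methyl-2-oxocyclobutyl]prop-2-en-1-yl (2RS)-2-bromopropanoate
Product: 9 (1R,2R,5S,6R)-2-ethenyl-6-hydroxy-1,5-dimethyl-3-oxabicyclo[4.2.0]octan-4-one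
Conditions: SmI2 (2.2 equiv), THF, −78 °C
Reagents that add atoms: none
Why: SmI2‑mediated intramolecular Reformatsky reaction: the Sm(III) ester enolate adds to the strained, aldehyde‑like cyclobutanone through a chelated chair, the tether forces the new C1–C10 bond cis to C5 (cis‑fused δ‑lactone), and the enolate methyl should sit pseudo‑equatorial on the forming lactone (C10‑Me cis to C1‑OH).

Step 6
Reactants: 9 (1R,2R,5S,6R)-2-ethenyl-6-hydroxy-1,5-dimethyl-3-oxabicyclo[4.2.0]octan-4-one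
Product: 10 (2S)-2-{(1R,2R)-1-hydroxy-2-[(1R)-1-hydroxyprop-2-en-1-yl]-2-methylcyclobutyl}-N-methoxy-N-methylpropanamide
Conditions: MeNH(OMe)·HCl, AlMe3, CH2Cl2, 0 °C → rt; Rochelle salt
Reagents that add atoms: N,O-dimethylhydroxylamine hydrochloride, CNOC.Cl
Why: Weinreb aminolysis of the lactone by the aluminium amide frees the C5 carbinol and stores C9 as an amide that should not relactonise.

Step 7
Reactants: 10 (2S)-2-{(1R,2R)-1-hydroxy-2-[(1R)-1-hydroxyprop-2-en-1-yl]-2-methylcyclobutyl}-N-methoxy-N-methylpropanamide; 11 propanoic anhydride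
Product: 12 (1R)-1-{(1R,2R)-2-hydroxy-2-[(2S)-1-[methoxy(methyl)amino]-1-oxopropan-2-yl]-1-methylcyclobutyl}prop-2-en-1-yl propanoate
Conditions: Et3N, DMAP (cat.), CH2Cl2, rt
Reagents that add atoms: none
Why: DMAP‑catalysed acylation should take the secondary allylic C5–OH and leave the tertiary cyclobutanol free; the propanoate carries C11–C13.

Step 8
Reactants: 12 (1R)-1-{(1R,2R)-2-hydroxy-2-[(2S)-1-[methoxy(methyl)amino]-1-oxopropan-2-yl]-1-methylcyclobutyl}prop-2-en-1-yl propanoate
Product: 13 (1R)-1-{(1R,2R)-2-hydroxy-1-methyl-2-[(2S)-1-oxopropan-2-yl]cyclobutyl}prop-2-en-1-yl propanoate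
Conditions: DIBAL‑H (2.2 equiv), THF, −78 °C; Rochelle salt
Reagents that add atoms: none
Why: DIBAL‑H reduction of a Weinreb amide stops at the chelated hemiaminal and releases the aldehyde on work‑up, and this should be faster than attack on the hindered neopentyl‑type propanoate.

Step 9
Reactants: 13 (1R)-1-{(1R,2R)-2-hydroxy-1-methyl-2-[(2S)-1-oxopropan-2-yl]cyclobutyl}prop-2-en-1-yl propanoate; 14 3-(methoxymethoxy)prop-1-ene
Product: 16 (1R)-1-{(1R,2R)-2-hydroxy-2-[(2R,3R,4R)-3-hydroxy-4-(methoxymethoxy)hex-5-en-2-yl]-1-methylcyclobutyl}prop-2-en-1-yl propanoate, via alkoxyallylborane 15 (not isolated)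
Conditions: 14, s‑BuLi, THF, −78 °C; (−)-Ipc2BOMe; BF3·OEt2; then 13, −78 °C; NaBO3·4H2O, THF/H2O
Reagents that add atoms: none
Why: Brown γ‑alkoxyallylboration: the closed chair transition state of the Z‑alkoxyallylborane gives the syn 1,2‑diol monoether, and the Ipc groups from (+)-α‑pinene direct Si‑face attack, setting C8 (R) and C9 (R) under reagent control.

Step 10
Reactants: 16 (1R)-1-{(1R,2R)-2-hydroxy-2-[(2R,3R,4R)-3-hydroxy-4-(methoxymethoxy)hex-5-en-2-yl]-1-methylcyclobutyl}prop-2-en-1-yl propanoate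
Product: 17 (1R)-1-{(1R,2R)-2-[(2R,3R,4R)-3-[(tert-butyldimethylsilyl)oxy]-4-(methoxymethoxy)hex-5-en-2-yl]-2-hydroxy-1-methylcyclobutyl}prop-2-en-1-yl propanoate
Conditions: TBSOTf (1.05 equiv), 2,6‑lutidine, CH2Cl2, −78 °C
Reagents that add atoms: tert-butyldimethylsilyl trifluoromethanesulfonate, CC(C)(C)[Si](C)(C)OS(=O)(=O)C(F)(F)F
Why: Silylation at low temperature should take the secondary C9–OH and leave the tertiary C1–OH, which is needed free for the fragmentation.

Step 11
Reactants: 17 (1R)-1-{(1R,2R)-2-[(2R,3R,4R)-3-[(tert-butyldimethylsilyl)oxy]-4-(methoxymethoxy)hex-5-en-2-yl]-2-hydroxy-1-methylcyclobutyl}prop-2-en-1-yl propanoate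
Product: 18 (1R,2R,3Z,5R,6R,7R,8R)-6-[(tert-butyldimethylsilyl)oxy]-8-hydroxy-5-(methoxymethoxy)-1,7-dimethylbicyclo[6.2.0]dec-3-en-2-yl propanoate
Conditions: Hoveyda–Grubbs II (10 mol%), toluene (2 mM), 80 °C
Reagents that add atoms: none
Why: Ring‑closing metathesis: the cis‑1,2 disposition of the two arms on the cyclobutane should favour closure to the Z‑cyclooctene C6=C7 with loss of ethene.

Step 12
Reactants: 18 (1R,2R,3Z,5R,6R,7R,8R)-6-[(tert-butyldimethylsilyl)oxy]-8-hydroxy-5-(methoxymethoxy)-1,7-dimethylbicyclo[6.2.0]dec-3-en-2-yl propanoate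
Product: 21 (2S)-2-[(1R,2Z,4R,5R,6R,7R,8R)-6-[(tert-butyldimethylsilyl)oxy]-8-hydroxy-5-(methoxymethoxy)-1,7-dimethylbicyclo[6.2.0]dec-2-en-4-yl]propanoic acid, via silyl ketene acetal 19 (not isolated), via silyl ester 20 (not isolated)
Conditions: TMSCl/Et3N, THF, −78 °C, then LDA (3 equiv, internal quench); → 50 °C; 1 M HCl
Reagents that add atoms: none
Why: Ireland–Claisen rearrangement: the suprafacial [3,3] shift places C11 on the face of C7 that carried the C5 oxygen, and a chair‑like transition state of the E silyl ketene acetal (methyl cis to the allylic oxygen) should set C11 with the methyl cis to H7 of the later lactone, which is also the thermodynamically preferred epimer.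

Step 13
Reactants: 21 (2S)-2-[(1R,2Z,4R,5R,6R,7R,8R)-6-[(tert-butyldimethylsilyl)oxy]-8-hydroxy-5-(methoxymethoxy)-1,7-dimethylbicyclo[6.2.0]dec-2-en-4-yl]propanoic acid
Product: 23 (4E,6S,7S,8R,9R,10R,11S)-9-[(tert-butyldimethylsilyl)oxy]-8-(methoxymethoxy)-1-oxogermacr-4-en-12,6-olide, via iodolactone 22 (not isolated)
Conditions: KOt‑Bu (1.0 equiv), THF, −78 °C; I2 (1.05 equiv), −78 → 0 °C, dark; recool to −78 °C, KOt‑Bu (1.3 equiv), → −40 °C; AcOH quench at −78 °C
Reagents that add atoms: none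
Why: The potassium carboxylate of 21 attacks the iodonium ion of the Z‑cyclooctene at C6 from the side‑chain face (5‑exo iodolactonisation, trans addition) to give the cis‑fused γ‑lactone 22 with the C5 iodide anti to the new C6–O bond; attack at the neopentyl C5, or by the neutral tertiary C1–OH (5‑endo), should not compete. Deprotonation of the cyclobutanol then triggers a concerted Grob fragmentation: the C1–O− lone pair pushes, the C1–C4 ring‑fusion bond anti‑periplanar to C5–I breaks, C4=C5 forms and iodide leaves, so the eight‑membered ring C1,C4–C10 expands by C2 and C3 to the cyclodecenone with release of the cyclobutane strain. The closest known reactions are Grob (Wharton‑type) fragmentations of γ‑halo and γ‑sulfonyloxy alkoxides and the fragmentation of ring‑fused cyclobutanols used for two‑carbon ring expansion. The lactone ring closes 5‑exo onto the iodonium ion; the ten‑membered ring is not closed but liberated by cleaving the zero‑atom bridge of the bicyclo[6.2.0]decane. C6 is set by intramolecular delivery cis to the C7 side chain, and the E geometry follows stereospecifically from the C4 configuration fixed in step 3 together with the anti iodolactonisation, which place C3 anti to C6 in the only rotamer that has C5–I anti to C1–C4. Fragmentation must outrun E2 (no anti hydrogen at C6, C4 quaternary), oxetane closure (a 2‑oxabicyclo[2.2.0]hexane) and retro‑aldol of the product (C9 oxygen silylated, cold acetic acid quench).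

Step 14
Reactants: 23 (4E,6S,7S,8R,9R,10R,11S)-9-[(tert-butyldimethylsilyl)oxy]-8-(methoxymethoxy)-1-oxogermacr-4-en-12,6-olide
Product: 24 (4E,6S,7S,8R,9R,10R,11S)-9-hydroxy-8-(methoxymethoxy)-1-oxogermacr-4-en-12,6-olide
Conditions: HF·pyridine, pyridine, THF, 0 °C → rt
Reagents that add atoms: none
Why: Buffered fluoride cleaves the TBS ether to unveil the C9 carbinol that directs the C1 reduction; the MOM ether and the lactone should survive.

Step 15
Reactants: 24 (4E,6S,7S,8R,9R,10R,11S)-9-hydroxy-8-(methoxymethoxy)-1-oxogermacr-4-en-12,6-olide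
Product: 25 (1S,4E,6S,7S,8R,9R,10S,11S)-9-acetoxy-1-hydroxy-8-(methoxymethoxy)germacr-4-en-12,6-olide
Conditions: SmI2 (0.3 equiv), CH3CHO (10 equiv), THF, −10 °C
Reagents that add atoms: acetaldehyde, CC=O
Why: Evans–Tishchenko reduction: the Sm‑bound hemiacetal formed from the C9 carbinol and acetaldehyde delivers hydride intramolecularly to C1, which should give the 1,3‑anti diol (C1 S) as its C9 monoacetate and so differentiates the two oxygens in one step.

Step 16
Reactants: 25 (1S,4E,6S,7S,8R,9R,10S,11S)-9-acetoxy-1-hydroxy-8-(methoxymethoxy)germacr-4-en-12,6-olide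
Product: 26 (1S,4E,6S,7S,8R,9R,10S,11S)-9-acetoxy-1-methoxy-8-(methoxymethoxy)germacr-4-en-12,6-olide
Conditions: Me3O·BF4, 1,8‑bis(dimethylamino)naphthalene, CH2Cl2, 0 °C → rt
Reagents that add atoms: trimethyloxonium tetrafluoroborate, C[O+](C)C.F[B-](F)(F)F
Why: Methylation with Meerwein's salt under non‑basic conditions should leave the lactone, the acetate and C11 untouched.

Step 17
Reactants: 26 (1S,4E,6S,7S,8R,9R,10S,11S)-9-acetoxy-1-methoxy-8-(methoxymethoxy)germacr-4-en-12,6-olide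
Product: 27 (1S,4E,6S,7S,8R,9R,10R,11S)-9-hydroxy-1-methoxy-8-(methoxymethoxy)germacr-4-en-12,6-olide
Conditions: K2CO3, MeOH, 0 °C; PPTS work‑up
Reagents that add atoms: none
Why: Methanolysis removes the secondary acetate; the γ‑lactone, if opened, should reclose on the mildly acidic work‑up, and C11 is already in its thermodynamically preferred configuration.

Step 18
Reactants: 27 (1S,4E,6S,7S,8R,9R,10R,11S)-9-hydroxy-1-methoxy-8-(methoxymethoxy)germacr-4-en-12,6-olide
Product: 28 (1S,4E,6S,7S,8R,10S,11S)-1-methoxy-8-(methoxymethoxy)-9-oxogermacr-4-en-12,6-olide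
Conditions: Dess–Martin periodinane, NaHCO3, CH2Cl2, 0 °C → rt
Reagents that add atoms: none
Why: Dess–Martin oxidation under buffered, near‑neutral conditions should give the C9 ketone without epimerising C8 or C10.

Step 19
Reactants: 28 (1S,4E,6S,7S,8R,10S,11S)-1-methoxy-8-(methoxymethoxy)-9-oxogermacr-4-en-12,6-olide
Product: 29 (1S,4E,6S,7R,8R,10S,11S)-8-hydroxy-1-methoxy-9-oxogermacr-4-en-12,6-olide
Conditions: Me2BBr, CH2Cl2, −78 °C; aq. NaHCO3/THF
Reagents that add atoms: none
Why: Bromodimethylborane cleaves the MOM acetal at −78 °C and should spare the methyl ether, the lactone and the trisubstituted olefin.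

Step 20
Reactants: 30 (2E)-2-methylbut-2-en-1-ol
Product: 31 [(2R,3R)-2,3-dimethyloxiran-2-yl]methanol
Conditions: Ti(OiPr)4, D‑(−)‑diethyl tartrate, t‑BuOOH, 4 Å MS, CH2Cl2, −20 °C
Reagents that add atoms: tert-butyl hydroperoxide, CC(C)(C)OO
Why: Katsuki–Sharpless asymmetric epoxidation: the D‑(−)‑tartrate catalyst should deliver oxygen to the face of the E allylic alcohol that gives the (2R,3R) cis‑dimethyl epoxy alcohol.

Step 21
Reactants: 31 [(2R,3R)-2,3-dimethyloxiran-2-yl]methanol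
Product: 32 (2S,3R)-2,3-dimethyloxirane-2-carboxylic acid
Conditions: RuCl3 (cat.), NaIO4, CCl4/MeCN/H2O, rt
Reagents that add atoms: sodium periodate, [Na+].[O-]I(=O)(=O)=O; water, O
Why: RuO4‑catalysed oxidation takes the primary alcohol to the acid without opening the epoxide; the C2 descriptor changes to S by CIP priority only.

Step 22
Reactants: 29 (1S,4E,6S,7R,8R,10S,11S)-8-hydroxy-1-methoxy-9-oxogermacr-4-en-12,6-olide; 32 (2S,3R)-2,3-dimethyloxirane-2-carboxylic acid
Product: 34 (1S,4E,6S,7S,8R,10S,11S)-1-methoxy-9-oxogermacr-4-en-12,6-olid-8-yl (2S,3R)-2,3-dimethyloxirane-2-carboxylate (CNP0145898.1), via mixed anhydride 33 (not isolated)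
Conditions: 32, 2,4,6‑trichlorobenzoyl chloride, Et3N, THF, 0 °C; then 29, DMAP, toluene, 0 °C
Reagents that add atoms: none
Why: Yamaguchi esterification through the mixed anhydride acylates the C8 α‑hydroxy ketone, and the low temperature and brief exposure to base should avoid epimerisation at C8/C10 and β‑elimination of methanol.

**Compound list**

1 | acrolein (prop-2-enal) | C=CC=O | starting material
2 | ethyl 2-(triphenyl-λ5-phosphanylidene)propanoate | CCOC(=O)C(C)=P(c1ccccc1)(c1ccccc1)c1ccccc1 | starting material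
3 | ethyl (2E)-2-methylpenta-2,4-dienoate | CCOC(=O)/C(C)=C/C=C | intermediate
4 | 1-[(2E)-penta-2,4-dien-2-yl]cyclopropan-1-ol | OC1(CC1)/C(C)=C/C=C | intermediate
5 | 1-[(2S,3R)-3-ethenyl-2-methyloxiran-2-yl]cyclopropan-1-ol (not isolated) | OC1(CC1)[C@@]1(C)O[C@@H]1C=C | intermediate
6 | (2R)-2-[(1R)-1-hydroxyprop-2-en-1-yl]-2-methylcyclobutan-1-one | O=C1CC[C@]1(C)[C@H](O)C=C | intermediate
7 | 2-bromopropanoyl bromide (racemic) | CC(Br)C(=O)Br | starting material
8 | (1R)-1-[(1R)-1-methyl-2-oxocyclobutyl]prop-2-en-1-yl (2RS)-2-bromopropanoate | O=C1CC[C@]1(C)[C@H](OC(=O)C(C)Br)C=C | intermediate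
9 | (1R,2R,5S,6R)-2-ethenyl-6-hydroxy-1,5-dimethyl-3-oxabicyclo[4.2.0]octan-4-one | O=C1O[C@H](C=C)[C@@]2(C)CC[C@@]2(O)[C@@H]1C | intermediate
10 | (2S)-2-{(1R,2R)-1-hydroxy-2-[(1R)-1-hydroxyprop-2-en-1-yl]-2-methylcyclobutyl}-N-methoxy-N-methylpropanamide | CON(C)C(=O)[C@@H](C)[C@]1(O)CC[C@]1(C)[C@H](O)C=C | intermediate
11 | propanoic anhydride | CCC(=O)OC(=O)CC | starting material
12 | (1R)-1-{(1R,2R)-2-hydroxy-2-[(2S)-1-[methoxy(methyl)amino]-1-oxopropan-2-yl]-1-methylcyclobutyl}prop-2-en-1-yl propanoate | CON(C)C(=O)[C@@H](C)[C@]1(O)CC[C@]1(C)[C@H](OC(=O)CC)C=C | intermediate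
13 | (1R)-1-{(1R,2R)-2-hydroxy-1-methyl-2-[(2S)-1-oxopropan-2-yl]cyclobutyl}prop-2-en-1-yl propanoate | O=C[C@@H](C)[C@]1(O)CC[C@]1(C)[C@H](OC(=O)CC)C=C | intermediate
14 | 3-(methoxymethoxy)prop-1-ene (allyl methoxymethyl ether) | C=CCOCOC | starting material
15 | [(2Z)-3-(methoxymethoxy)prop-2-en-1-yl]bis(isopinocampheyl)borane, Ipc groups from (+)-α-pinene (not isolated) | COCO/C=C\CB([C@@H]1C[C@@H]2C[C@H]([C@H]1C)C2(C)C)[C@@H]1C[C@@H]2C[C@H]([C@H]1C)C2(C)C | intermediate
16 | (1R)-1-{(1R,2R)-2-hydroxy-2-[(2R,3R,4R)-3-hydroxy-4-(methoxymethoxy)hex-5-en-2-yl]-1-methylcyclobutyl}prop-2-en-1-yl propanoate | C=C[C@@H](OCOC)[C@H](O)[C@@H](C)[C@]1(O)CC[C@]1(C)[C@H](OC(=O)CC)C=C | intermediate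
17 | (1R)-1-{(1R,2R)-2-[(2R,3R,4R)-3-[(tert-butyldimethylsilyl)oxy]-4-(methoxymethoxy)hex-5-en-2-yl]-2-hydroxy-1-methylcyclobutyl}prop-2-en-1-yl propanoate | C=C[C@@H](OCOC)[C@H](O[Si](C)(C)C(C)(C)C)[C@@H](C)[C@]1(O)CC[C@]1(C)[C@H](OC(=O)CC)C=C | intermediate
18 | (1R,2R,3Z,5R,6R,7R,8R)-6-[(tert-butyldimethylsilyl)oxy]-8-hydroxy-5-(methoxymethoxy)-1,7-dimethylbicyclo[6.2.0]dec-3-en-2-yl propanoate | CCC(=O)O[C@@H]1/C=C\[C@@H](OCOC)[C@H](O[Si](C)(C)C(C)(C)C)[C@@H](C)[C@]2(O)CC[C@]12C | intermediate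
19 | (E)-O-trimethylsilyl ketene acetal of 18 carrying a C1–O–SiMe3 group (not isolated) | C/C=C(/O[Si](C)(C)C)O[C@@H]1/C=C\[C@@H](OCOC)[C@H](O[Si](C)(C)C(C)(C)C)[C@@H](C)[C@]2(O[Si](C)(C)C)CC[C@]12C | intermediate
20 | trimethylsilyl ester of 21 carrying a C1–O–SiMe3 group (not isolated) | C[Si](C)(C)OC(=O)[C@@H](C)[C@H]1/C=C\[C@@]2(C)CC[C@@]2(O[Si](C)(C)C)[C@H](C)[C@@H](O[Si](C)(C)C(C)(C)C)[C@@H]1OCOC | intermediate
21 | (2S)-2-[(1R,2Z,4R,5R,6R,7R,8R)-6-[(tert-butyldimethylsilyl)oxy]-8-hydroxy-5-(methoxymethoxy)-1,7-dimethylbicyclo[6.2.0]dec-2-en-4-yl]propanoic acid | OC(=O)[C@@H](C)[C@H]1/C=C\[C@@]2(C)CC[C@@]2(O)[C@H](C)[C@@H](O[Si](C)(C)C(C)(C)C)[C@@H]1OCOC | intermediate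
22 | tricyclic iodolactone (germacrane numbering 1R,4S,5R,6R,7R,8R,9R,10R,11S): cis-fused γ-lactone C12(=O)–O–C6, C5 iodide trans to the lactone oxygen, free C1–OH, C9–OTBS, C8–OMOM (not isolated) | C[C@@H]1C(=O)O[C@H]2[C@H](I)[C@@]3(C)CC[C@@]3(O)[C@H](C)[C@@H](O[Si](C)(C)C(C)(C)C)[C@H](OCOC)[C@@H]12 | intermediate
23 | (4E,6S,7S,8R,9R,10R,11S)-9-[(tert-butyldimethylsilyl)oxy]-8-(methoxymethoxy)-1-oxogermacr-4-en-12,6-olide | O=C1CC/C(C)=C/[C@@H]2OC(=O)[C@@H](C)[C@@H]2[C@@H](OCOC)[C@H](O[Si](C)(C)C(C)(C)C)[C@H]1C | intermediate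
24 | (4E,6S,7S,8R,9R,10R,11S)-9-hydroxy-8-(methoxymethoxy)-1-oxogermacr-4-en-12,6-olide | O=C1CC/C(C)=C/[C@@H]2OC(=O)[C@@H](C)[C@@H]2[C@@H](OCOC)[C@H](O)[C@H]1C | intermediate
25 | (1S,4E,6S,7S,8R,9R,10S,11S)-9-acetoxy-1-hydroxy-8-(methoxymethoxy)germacr-4-en-12,6-olide | O[C@H]1CC/C(C)=C/[C@@H]2OC(=O)[C@@H](C)[C@@H]2[C@@H](OCOC)[C@H](OC(C)=O)[C@H]1C | intermediate
26 | (1S,4E,6S,7S,8R,9R,10S,11S)-9-acetoxy-1-methoxy-8-(methoxymethoxy)germacr-4-en-12,6-olide | CO[C@H]1CC/C(C)=C/[C@@H]2OC(=O)[C@@H](C)[C@@H]2[C@@H](OCOC)[C@H](OC(C)=O)[C@H]1C | intermediate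
27 | (1S,4E,6S,7S,8R,9R,10R,11S)-9-hydroxy-1-methoxy-8-(methoxymethoxy)germacr-4-en-12,6-olide | CO[C@H]1CC/C(C)=C/[C@@H]2OC(=O)[C@@H](C)[C@@H]2[C@@H](OCOC)[C@H](O)[C@H]1C | intermediate
28 | (1S,4E,6S,7S,8R,10S,11S)-1-methoxy-8-(methoxymethoxy)-9-oxogermacr-4-en-12,6-olide | CO[C@H]1CC/C(C)=C/[C@@H]2OC(=O)[C@@H](C)[C@@H]2[C@@H](OCOC)C(=O)[C@H]1C | intermediate
29 | (1S,4E,6S,7R,8R,10S,11S)-8-hydroxy-1-methoxy-9-oxogermacr-4-en-12,6-olide | CO[C@H]1CC/C(C)=C/[C@@H]2OC(=O)[C@@H](C)[C@@H]2[C@@H](O)C(=O)[C@H]1C | intermediate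
30 | (2E)-2-methylbut-2-en-1-ol (tiglyl alcohol) | C/C=C(\C)CO | starting material
31 | [(2R,3R)-2,3-dimethyloxiran-2-yl]methanol | OC[C@@]1(C)O[C@@H]1C | intermediate
32 | (2S,3R)-2,3-dimethyloxirane-2-carboxylic acid | OC(=O)[C@@]1(C)O[C@@H]1C | intermediate
33 | (2S,3R)-2,3-dimethyloxirane-2-carboxylic 2,4,6-trichlorobenzoic anhydride (not isolated) | O=C(OC(=O)[C@@]1(C)O[C@@H]1C)c1c(Cl)cc(Cl)cc1Cl | intermediate
34 | (1S,4E,6S,7S,8R,10S,11S)-1-methoxy-9-oxogermacr-4-en-12,6-olid-8-yl (2S,3R)-2,3-dimethyloxirane-2-carboxylate (CNP0145898.1) | CO[C@H]1CC/C(C)=C/[C@@H]2OC(=O)[C@@H](C)[C@@H]2[C@@H](OC(=O)[C@@]2(C)O[C@@H]2C)C(=O)[C@H]1C | target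

**Summary**

Total step count: 22. Longest linear sequence: 20 steps (steps 1–19 and 22); steps 20–21 make the side‑chain acid.

**Steps most likely to fail, each with a fallback**

Step 13 (iodolactonisation/Grob fragmentation). The alkoxide may not populate the rotamer in which C5–I is anti to C1–C4. Silyl migration from O9 to O1, lactone enolisation or base‑induced breakdown of the β‑silyloxy ketone product could then outpace the fragmentation. The fallback sets out from 21 and replaces the anionic trigger by a homolytic one. The iodolactonisation is run alone (I2, NaHCO3, MeCN/H2O, 0 °C) and the iodolactone 22 is isolated. It is then submitted to a hypoiodite fragmentation (PhI(OAc)2, I2, hν, cyclohexane/CH2Cl2). O–I homolysis gives the C1 alkoxy radical, β‑scission of the strained C1–C4 bond gives the tertiary C4 radical, and this expels the β‑iodine atom. This needs neither base nor an anti‑periplanar arrangement and comes back to the route at 23; the olefin geometry is then no longer stereospecific and would have to be checked.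

Step 2 (Kulinkovich reaction on a conjugated dienoate). Ligand exchange of the titanacyclopropane with the terminal vinyl group, or reduction of the diene, may compete with double addition to the ester. The fallback sets out from 3 and builds the cyclopropanol by cyclopropanation of an enol ether. Aminolysis (MeNH(OMe)·HCl, i‑PrMgCl) gives (2E)-N-methoxy-N,2-dimethylpenta-2,4-dienamide F1. MeMgBr gives (3E)-3-methylhexa-3,5-dien-2-one F2. Kinetic enolisation and silylation (LDA, TMSCl, −78 °C) give trimethyl{[(3E)-3-methylhexa-1,3,5-trien-2-yl]oxy}silane F3. Furukawa–Simmons–Smith cyclopropanation of the electron‑rich enol ether double bond (Et2Zn, CH2I2) gives trimethyl({1-[(2E)-penta-2,4-dien-2-yl]cyclopropyl}oxy)silane F4. Desilylation (K2CO3, MeOH) comes back to the route at 4.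

Step 11 (ring‑closing metathesis to the cyclooctene). Initiation at two branched, oxygen‑flanked olefins may be slow, so that oligomerisation or olefin migration takes over. The fallback sets out from 16 and moves the ring closure ahead of the silylation. The smaller substrate with the free C9 carbinol is cyclised (Hoveyda–Grubbs II, 1,4‑benzoquinone, toluene, high dilution) to (1R,2R,3Z,5R,6R,7R,8R)-6,8-dihydroxy-5-(methoxymethoxy)-1,7-dimethylbicyclo[6.2.0]dec-3-en-2-yl propanoate F5. Selective silylation of its secondary C9–OH (TBSOTf, 2,6‑lutidine, −78 °C) comes back to the route at 18.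

Further compounds
F0 | step 13 | none | none
F1 | step 2 | (2E)-N-methoxy-N,2-dimethylpenta-2,4-dienamide | CON(C)C(=O)/C(C)=C/C=C
F2 | step 2 | (3E)-3-methylhexa-3,5-dien-2-one | CC(=O)/C(C)=C/C=C
F3 | step 2 | trimethyl{[(3E)-3-methylhexa-1,3,5-trien-2-yl]oxy}silane | C=C(O[Si](C)(C)C)/C(C)=C/C=C
F4 | step 2 | trimethyl({1-[(2E)-penta-2,4-dien-2-yl]cyclopropyl}oxy)silane | C[Si](C)(C)OC1(CC1)/C(C)=C/C=C
F5 | step 11 | (1R,2R,3Z,5R,6R,7R,8R)-6,8-dihydroxy-5-(methoxymethoxy)-1,7-dimethylbicyclo[6.2.0]dec-3-en-2-yl propanoate | CCC(=O)O[C@@H]1/C=C\[C@@H](OCOC)[C@H](O)[C@@H](C)[C@]2(O)CC[C@]12C
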